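(The readings stem from a simulated flask for an exercise; the scatter is artificial.)

The flask starts slowly. In south, 1.9% of the charge stands in chains after 0.200 min, and free monomer decays faster as living ends form from initiator. Once they have formed, each molecule of free monomer meets a nearly steady number of ends, so it decays with a single time constant (pseudo-first-order).

| flask | free monomer | initiator | remark | time |
|---|---|---|---|---|
| south | 2 M (in portions, 3) | 28 mM | run made earlier; portions every 1.0 min |  |
| south-east | 2 M (in portions, 3) | 44 mM | run made earlier; portions every 1.0 min |  |
| ash | 2.0 M (in portions, 3) | 20 mM | the portions of free monomer follow each other after 1.0 min, the first at the start | 3.0 min |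
| maple | 2.0 M (in portions, 3) | 20 mM | the portions of free monomer follow each other after 2.0 min, the first at the start | 3.0 min |
| cedar | 2.0 M (in portions, 3) | 20 mM | the portions of free monomer follow each other after 4.0 min, the first at the start | 3.0 min |

| run | time / min | monomer in chains / % |
|---|---|---|
| south | 0.200 | 1.9 |
| south | 0.333 | 5.1 |
| south | 0.500 | 9.6 |
| south | 0.833 | 17.2 |
| south | 1.33 | 38.6 |
| south | 2.50 | 83.2 |
| south-east | 0.200 | 3.1 |
| south-east | 0.333 | 7.4 |
| south-east | 0.500 | 12.8 |
| south-east | 0.833 | 22.1 |
| south-east | 1.33 | 47.1 |
| south-east | 2.50 | 90.5 |

(scatter of a reading: 0.3 percentage points)

- amount of monomer in chains at the end, in percent of the free monomer charged for ash, maple, cedar, in this order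
- how that number moves from the first to the last of them (falls, then rises / falls all the way / rises all the way / rises, then falls / hardly changes)

- the earlier runs were read with a standard deviation of 0.3 percentage points
- percentages count the whole charge, also what has not yet gone in
- "hardly changes" means that all values lie within two and a half points (for a concentration: within two and a half percent of the largest)

The bench rule of thumb says that what has gone in has reacted, so chains equal the fed share at 3.0 min. That share is the whole charge in ash, 66.7% in maple and 33.3% in cedar, whose second portion comes after the reading.

The rule needs a time constant. Between 0.500 min and 0.833 min, free monomer in south-east decays 1.56 times as fast as in south, and the initiator ratio is 1.57, so the rate follows initiator. The time constant there reads 0.552 min. Across the last portion of south-east, with the leftover carried through, it reads 0.368 min. Scaled by initiator to 20 mM, this gives the lifetime of free monomer, 0.809 min.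

The border of the rule is the age, at the reading, of the last portion to have gone in, divided by this lifetime. That ratio is 3.71 in cedar, where the rule holds, but 1.24 in ash and maple, where much of the last portion is still free. Decaying each portion by its own age, and ignoring the slow start, my reckoning gives 86.7%, 56.2% and 32.5%.

The forecast says 88%, 56% and 32%, falls all the way, holding that “initiation needs monomer and is not instantaneous”.

The flasks give 87.9%, 55.9% and 31.7%: the number falls all the way.

    free monomer + initiator → living end + monomer in chains (k = 0.0390 M⁻¹ s⁻¹)
    free monomer + living end → monomer in chains + living end, rate k2*[living end]*[free monomer] (k = 1.20 M⁻¹ s⁻¹)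
    free monomer + initiator → spent initiator (k = 4.60 × 10⁻⁴ M⁻¹ s⁻¹)

Cedar's 31.7% comes from the drawn-out feeding together with the reading at 3.0 min: with the drawn-out feeding taken away and the whole charge put in at the start, cedar gives 97.9%, and with the early reading taken away and the flask read at 30.0 min instead, it gives >99.9%. Over the second half of cedar, the lifetime takes 9.77% free monomer at 1.50 min down to 1.53% by 3.0 min, and at 3.00 min the flask holds 1.7%. In ash, 14.6% at 2.00 min plus the last portion decays to 13.9% by 3.0 min, and at 3.00 min the flask holds 12%.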